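**Retrosynthetic overview**
1. Kuwanon L ⇐ heptaacetate 21 ⇐ arylboronic acid 18 (the complete methylcyclohexene half, three stereocentres in place) + 5,7-diacetoxychromone 20. The bond from pyranone C2 to B-ring carbon C1' is made last, by Rh-catalysed asymmetric 1,4-arylation that also creates C2.
2. Enabling feature: flavanone C2 is the β-carbon of the C4 ketone inside the O1–C2–C3–C4 pyranone ring, so at the C2=C3 oxidation level the right half is a flat, achiral chromone (cyclic vinylogous ester acceptor). C1' of the B ring lies ortho/para to the two resorcinol oxygens with only H at C6', the position that brominates first in 2,6-dihydroxybenzaldehyde and can therefore carry boron.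
3. 18 ⇐ aryl bromide 16 ⇐ exo-selective, chiral-borate-directed Diels–Alder reaction of 2'-hydroxychalcone triacetate 7 with bromoaryl diene 13; this closes the cyclohexene and sets its three contiguous stereocentres.
4. Ring order: the benzene rings and the pyranone ring are bought; the cyclohexene is the only ring formed (step 10); the pyranone is saturated at C2–C3 in the key step. Acetates are the only late protecting group and come off in one near-neutral step, because base opens the flavanone at C2 and acid endangers the phenol/alkene/ketone array.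

Key step: step 13

Assumption (chemistry): the sense of induction of the (R)-VANOL borate in step 10 (attack on the Cα-Re/Cβ-Re face of the chelated chalcone) and of the (S)-bisphosphine–rhodium catalyst in step 13 ((S) at C2) follows the accepted models for these reaction classes; should either prove opposite, the antipodal ligand is used and nothing else changes.

Step 1
Reactants: 1 2',4'-dihydroxyacetophenone
Product: 2 1-[2-hydroxy-4-(methoxymethoxy)phenyl]ethan-1-one
Conditions: MOMCl (1.1 equiv), K2CO3, acetone, 0 °C to rt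
Reagents that add atoms: chloromethyl methyl ether (MOMCl), COCCl
Why: Williamson-type O-alkylation should occur only at the 4-OH, because the 2-OH is hydrogen-bonded to the ketone and far less nucleophilic.

Step 2
Reactants: 3 2,4-dihydroxybenzaldehyde
Product: 4 2,4-bis(methoxymethoxy)benzaldehyde
Conditions: MOMCl (2.6 equiv), i-Pr2NEt, CH2Cl2, 0 °C to reflux
Reagents that add atoms: chloromethyl methyl ether (MOMCl), COCCl
Why: Exhaustive O-alkylation (acetal formation) masks both phenols as base-stable MOM ethers so that the aldehyde remains electrophilic in the hydroxide-mediated condensation.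

Step 3
Reactants: 2 1-[2-hydroxy-4-(methoxymethoxy)phenyl]ethan-1-one; 4 2,4-bis(methoxymethoxy)benzaldehyde
Product: 5 (E)-3-[2,4-bis(methoxymethoxy)phenyl]-1-[2-hydroxy-4-(methoxymethoxy)phenyl]prop-2-en-1-one
Conditions: KOH (50% aq.), EtOH, rt; then AcOH to pH 6
Reagents that add atoms: none
Why: Claisen–Schmidt condensation (aldol addition, E1cB dehydration) should give the E-enone as the conjugated, thermodynamically favoured isomer.

Step 4
Reactants: 5 (E)-3-[2,4-bis(methoxymethoxy)phenyl]-1-[2-hydroxy-4-(methoxymethoxy)phenyl]prop-2-en-1-one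
Product: 6 (E)-1,3-bis(2,4-dihydroxyphenyl)prop-2-en-1-one (2,2',4,4'-tetrahydroxychalcone)
Conditions: 3 M HCl (aq.), MeOH, 50 °C, short reaction time
Reagents that add atoms: none
Why: Acid-catalysed acetal exchange with methanol cleaves the three MOM ethers, and the short exposure keeps the chalcone from cyclising.

Step 5
Reactants: 6 (E)-1,3-bis(2,4-dihydroxyphenyl)prop-2-en-1-one
Product: 7 (E)-3-(2,4-diacetoxyphenyl)-1-(4-acetoxy-2-hydroxyphenyl)prop-2-en-1-one
Conditions: Ac2O (3.1 equiv), pyridine, CH2Cl2, 0 °C
Reagents that add atoms: acetic anhydride, CC(=O)OC(C)=O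
Why: Pyridine-mediated O-acylation esterifies the three free phenols and should leave the ketone-chelated 2'-OH, which the boron-directed cycloaddition needs.

Step 6
Reactants: 8 2,6-dihydroxybenzaldehyde
Product: 9 3-bromo-2,6-dihydroxybenzaldehyde
Conditions: NBS (1.0 equiv), MeCN, −10 °C
Reagents that add atoms: N-bromosuccinimide, O=C1CCC(=O)N1Br
Why: Electrophilic aromatic bromination goes to C3, which is ortho to one hydroxyl and para to the other, while C4 is meta to both and para to the formyl group.

Step 7
Reactants: 9 3-bromo-2,6-dihydroxybenzaldehyde; 10 1-(triphenyl-λ5-phosphanylidene)propan-2-one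
Product: 11 (E)-4-(3-bromo-2,6-dihydroxyphenyl)but-3-en-2-one
Conditions: THF, 50 °C
Reagents that add atoms: none
Why: Wittig olefination with a stabilised ylide is neutral, tolerates the free phenols and should give the E-enone.

Step 8
Reactants: 11 (E)-4-(3-bromo-2,6-dihydroxyphenyl)but-3-en-2-one
Product: 12 (E)-4-(2,6-diacetoxy-3-bromophenyl)but-3-en-2-one
Conditions: Ac2O, pyridine, DMAP (cat.), CH2Cl2, 0 °C to rt
Reagents that add atoms: acetic anhydride, CC(=O)OC(C)=O
Why: DMAP-catalysed O-acylation installs the small, electron-withdrawing acetates that make the later aryl diene acid-stable and keep the position next to the future C–B bond unhindered.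

Step 9
Reactants: 12 (E)-4-(2,6-diacetoxy-3-bromophenyl)but-3-en-2-one
Product: 13 (E)-1-(2,6-diacetoxy-3-bromophenyl)-3-methylbuta-1,3-diene
Conditions: Zn, CH2Br2, TiCl4, THF, 0 °C; then 12, CH2Cl2, rt
Reagents that add atoms: dibromomethane, BrCBr
Why: Takai–Lombardo methylenation converts the ketone into the 1,1-disubstituted alkene under non-basic conditions that spare aryl acetates and the aryl bromide, and the E-styryl geometry is untouched.

Step 10
Reactants: 7 (E)-3-(2,4-diacetoxyphenyl)-1-(4-acetoxy-2-hydroxyphenyl)prop-2-en-1-one; 13 (E)-1-(2,6-diacetoxy-3-bromophenyl)-3-methylbuta-1,3-diene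
Product: 16 4-bromo-2-[(1S,5R,6S)-6-(4-acetoxy-2-hydroxybenzoyl)-5-(2,4-diacetoxyphenyl)-3-methylcyclohex-2-en-1-yl]-1,3-phenylene diacetate (all-trans exo adduct), via chalcone borate chelate 14 (not isolated), via cycloadduct borate chelate 15 (not isolated)
Conditions: (R)-VANOL (1.2 equiv), BH3·THF (1.2 equiv), AcOH (1.2 equiv), THF, rt; then 7; then 13 (1.5 equiv), rt to 40 °C; aq. NH4Cl; SiO2
Reagents that add atoms: (R)-VANOL, Oc1c(-c2c(O)c3ccccc3cc2-c2ccccc2)c(-c2ccccc2)cc2ccccc12; borane–tetrahydrofuran, B.C1CCOC1 (their atoms are held only in 14 and 15 and leave on work-up)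
Why: Chelate-directed Diels–Alder reaction of a 2'-hydroxychalcone promoted by a chiral borate: boron ties the 2'-O and C=O into spiro-borate 14, lowering the enone LUMO and letting the vaulted binaphthol shield the Cα-Si/Cβ-Si face, so the diene should add exo to the Cα-Re/Cβ-Re face with its CH2 terminus bonding to Cβ, closing the cyclohexene and setting C1 (S), C6 (S) and C5 (R) as the all-trans array, with the endo diastereomer removed on silica.

Step 11
Reactants: 16 4-bromo-2-[(1S,5R,6S)-6-(4-acetoxy-2-hydroxybenzoyl)-5-(2,4-diacetoxyphenyl)-3-methylcyclohex-2-en-1-yl]-1,3-phenylene diacetate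
Product: 18 {2,4-diacetoxy-3-[(1S,5R,6S)-6-(4-acetoxy-2-hydroxybenzoyl)-5-(2,4-diacetoxyphenyl)-3-methylcyclohex-2-en-1-yl]phenyl}boronic acid, via pinacol boronate 17 (not isolated)
Conditions: B2pin2 (1.5 equiv), PdCl2(dppf) (5 mol %), KOAc, 1,4-dioxane, 85 °C; then NaIO4, 1 M HCl, THF/H2O, rt
Reagents that add atoms: bis(pinacolato)diboron, CC1(C)OB(OC1(C)C)B1OC(C)(C)C(C)(C)O1; water, O
Why: Miyaura borylation at the only C–Br bond followed in the same flask by periodate cleavage of the pinacol ester should free the boronic acid for a base-free rhodium step, under neutral to mildly acidic conditions that spare the acetates, the ketone, the alkene and the stereocentres.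

Step 12
Reactants: 19 5,7-dihydroxychromone (5,7-dihydroxy-4H-chromen-4-one)
Product: 20 5,7-diacetoxychromone (4-oxo-4H-chromene-5,7-diyl diacetate)
Conditions: Ac2O, pyridine, DMAP (cat.), rt
Reagents that add atoms: acetic anhydride, CC(=O)OC(C)=O
Why: DMAP-catalysed O-acylation also esterifies the hydrogen-bonded 5-OH, which removes acidic protons from the acceptor and makes the C2=C3 bond more electrophilic.

Step 13
Reactants: 18 {2,4-diacetoxy-3-[(1S,5R,6S)-6-(4-acetoxy-2-hydroxybenzoyl)-5-(2,4-diacetoxyphenyl)-3-methylcyclohex-2-en-1-yl]phenyl}boronic acid; 20 5,7-diacetoxychromone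
Product: 21 (2S)-2-{2,4-diacetoxy-3-[(1S,5R,6S)-6-(4-acetoxy-2-hydroxybenzoyl)-5-(2,4-diacetoxyphenyl)-3-methylcyclohex-2-en-1-yl]phenyl}-4-oxochromane-5,7-diyl diacetate (Kuwanon L heptaacetate)
Conditions: 18 (1.0 equiv), 20 (2.0 equiv), [Rh(OH)((S)-MeO-F12-BIPHEP)]2 (1.5 mol %), toluene/H2O (10:1), 25 °C
Reagents that add atoms: none
Why: Hayashi–Miyaura reaction: transmetalation of 18 to Rh(I)–OH gives an aryl–rhodium that carbometalates the C2=C3 bond of 20 (aryl to C2), and water protonates the resulting oxa-π-allyl rhodium enolate, releasing 21 and regenerating Rh–OH. The closest known reaction type is the Rh-catalysed asymmetric 1,4-addition of arylboronic acids to chromones, which covers 5,7-dioxygenated chromones and ortho-oxygenated arylboron partners. No ring is closed: the pyranone enters intact and is only saturated at C2–C3, while the step forms the one C–C bond that joins the two halves. The new stereocentre C2 is set by the C2-symmetric (S)-bisphosphine on rhodium, which selects one face of the flat, achiral chromone irrespective of the three distant cyclohexene stereocentres, and any 2R epimer would be a separable diastereomer. The step needs 1,4- over 1,2-addition, addition over protodeboronation and no E1cB ring opening of the enolate. These are secured by the base-free hydroxo catalyst with an electron-poor ligand at 25 °C, by the cheap chromone in excess, by acetates that lower the electron density of the boron-bearing ring, and by the absence of free A- or B-ring phenols in the product, which keeps C2 configurationally stable.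

Step 14
Reactants: 21 Kuwanon L heptaacetate
Product: 22 Kuwanon L, (2S)-2-{3-[(1S,5R,6S)-6-(2,4-dihydroxybenzoyl)-5-(2,4-dihydroxyphenyl)-3-methylcyclohex-2-en-1-yl]-2,4-dihydroxyphenyl}-5,7-dihydroxychroman-4-one
Conditions: NH4OAc (excess), MeOH/THF/H2O (degassed), rt; work-up at pH 5–6
Reagents that add atoms: none
Why: Ammonium-acetate-mediated solvolysis of aryl acetates runs near neutrality, so it should avoid both the phenoxide-triggered opening of the flavanone at C2 (base) and the ketalisation or phenol–alkene cyclisation of the cyclohexene half (acid).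

**Compound list**
1 | 2',4'-dihydroxyacetophenone | CC(=O)c1ccc(O)cc1O | starting material
2 | 1-[2-hydroxy-4-(methoxymethoxy)phenyl]ethan-1-one | CC(=O)c1ccc(OCOC)cc1O | intermediate
3 | 2,4-dihydroxybenzaldehyde | O=Cc1ccc(O)cc1O | starting material
4 | 2,4-bis(methoxymethoxy)benzaldehyde | COCOc1ccc(C=O)c(OCOC)c1 | intermediate
5 | (E)-3-[2,4-bis(methoxymethoxy)phenyl]-1-[2-hydroxy-4-(methoxymethoxy)phenyl]prop-2-en-1-one | COCOc1ccc(C(=O)/C=C/c2ccc(OCOC)cc2OCOC)c(O)c1 | intermediate
6 | (E)-1,3-bis(2,4-dihydroxyphenyl)prop-2-en-1-one | O=C(/C=C/c1ccc(O)cc1O)c1ccc(O)cc1O | intermediate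
7 | (E)-3-(2,4-diacetoxyphenyl)-1-(4-acetoxy-2-hydroxyphenyl)prop-2-en-1-one | CC(=O)Oc1ccc(C(=O)/C=C/c2ccc(OC(C)=O)cc2OC(C)=O)c(O)c1 | intermediate
8 | 2,6-dihydroxybenzaldehyde | O=Cc1c(O)cccc1O | starting material
9 | 3-bromo-2,6-dihydroxybenzaldehyde | O=Cc1c(O)ccc(Br)c1O | intermediate
10 | 1-(triphenyl-λ5-phosphanylidene)propan-2-one | CC(=O)C=P(c1ccccc1)(c1ccccc1)c1ccccc1 | starting material
11 | (E)-4-(3-bromo-2,6-dihydroxyphenyl)but-3-en-2-one | CC(=O)/C=C/c1c(O)ccc(Br)c1O | intermediate
12 | (E)-4-(2,6-diacetoxy-3-bromophenyl)but-3-en-2-one | CC(=O)/C=C/c1c(OC(C)=O)ccc(Br)c1OC(C)=O | intermediate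
13 | (E)-1-(2,6-diacetoxy-3-bromophenyl)-3-methylbuta-1,3-diene | CC(=C)/C=C/c1c(OC(C)=O)ccc(Br)c1OC(C)=O | intermediate
14 | spiro-borate chelate of chalcone 7 (2'-O and C=O on boron) with (R)-VANOL | CC(=O)Oc1ccc2c(c1)O[B-]1(Oc3c(-c4c(O1)c5ccccc5cc4-c4ccccc4)c(-c4ccccc4)cc4ccccc34)[O+]=C2/C=C/c1ccc(OC(C)=O)cc1OC(C)=O | intermediate
15 | spiro-borate chelate of cycloadduct 16 with (R)-VANOL | CC1=C[C@H](c2c(OC(C)=O)ccc(Br)c2OC(C)=O)[C@@H](C2=[O+][B-]3(Oc4c(-c5c(O3)c6ccccc6cc5-c5ccccc5)c(-c5ccccc5)cc5ccccc45)Oc3cc(OC(C)=O)ccc23)[C@H](c2ccc(OC(C)=O)cc2OC(C)=O)C1 | intermediate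
16 | 4-bromo-2-[(1S,5R,6S)-6-(4-acetoxy-2-hydroxybenzoyl)-5-(2,4-diacetoxyphenyl)-3-methylcyclohex-2-en-1-yl]-1,3-phenylene diacetate | CC1=C[C@H](c2c(OC(C)=O)ccc(Br)c2OC(C)=O)[C@@H](C(=O)c2ccc(OC(C)=O)cc2O)[C@H](c2ccc(OC(C)=O)cc2OC(C)=O)C1 | intermediate
17 | pinacol boronate of 16 (Bpin in place of Br) | CC1=C[C@H](c2c(OC(C)=O)ccc(B3OC(C)(C)C(C)(C)O3)c2OC(C)=O)[C@@H](C(=O)c2ccc(OC(C)=O)cc2O)[C@H](c2ccc(OC(C)=O)cc2OC(C)=O)C1 | intermediate
18 | {2,4-diacetoxy-3-[(1S,5R,6S)-6-(4-acetoxy-2-hydroxybenzoyl)-5-(2,4-diacetoxyphenyl)-3-methylcyclohex-2-en-1-yl]phenyl}boronic acid | CC1=C[C@H](c2c(OC(C)=O)ccc(B(O)O)c2OC(C)=O)[C@@H](C(=O)c2ccc(OC(C)=O)cc2O)[C@H](c2ccc(OC(C)=O)cc2OC(C)=O)C1 | intermediate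
19 | 5,7-dihydroxychromone | O=c1ccoc2cc(O)cc(O)c12 | starting material
20 | 5,7-diacetoxychromone | CC(=O)Oc1cc(OC(C)=O)c2c(=O)ccoc2c1 | intermediate
21 | Kuwanon L heptaacetate (2-OH of the benzoyl group free), (2S) at the flavanone, (1S,5R,6S) in the cyclohexene | CC1=C[C@H](c2c(OC(C)=O)ccc([C@@H]3CC(=O)c4c(OC(C)=O)cc(OC(C)=O)cc4O3)c2OC(C)=O)[C@@H](C(=O)c2ccc(OC(C)=O)cc2O)[C@H](c2ccc(OC(C)=O)cc2OC(C)=O)C1 | intermediate
22 | Kuwanon L | CC1=C[C@H](c2c(O)ccc([C@@H]3CC(=O)c4c(O)cc(O)cc4O3)c2O)[C@@H](C(=O)c2ccc(O)cc2O)[C@H](c2ccc(O)cc2O)C1 | target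

Total steps: 14. Longest linear sequence: 8 steps (6, 7, 8, 9, 10, 11, 13, 14; the chalcone branch 1 or 2, 3, 4, 5, 10, 11, 13, 14 is equally long).

**Steps most likely to fail**

First, step 13. The aryl group on rhodium carries an ortho acetoxy group buttressed by the neighbouring cyclohexenyl substituent, so transmetalation and insertion may be slow and protodeboronation may win; catalyst control of the C2 face may also be incomplete. The fallback separates bond formation from stereocontrol and sets out from 18 and 20. A Pd(II)-catalysed oxidative boron–Heck coupling (Pd(TFA)2, 2,2'-bipyridine, O2 or benzoquinone, 80 °C) should give the flavone F1; because no stereocentre is formed it can be forced thermally. Conjugate reduction of F1 with a copper hydride (Cu(OAc)2, a chiral bisphosphine such as DTBM-SEGPHOS, a hydrosilane; or the hexameric triphenylphosphine copper hydride) then sets C2. Compound 21 and its 2R epimer F2 are diastereomers and separable by chromatography; F2 is dehydrogenated back to F1 (DDQ) and recycled. The route is rejoined at 21.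

Second, step 10. The chelate-directed cycloaddition may give insufficient exo (all-trans) selectivity or incomplete facial control, since exo and endo transition states are close in energy for this class. The fallback sets out from 7 and 13 and gives up reagent control. The cycloaddition is run without the chiral borate, under silver-nanoparticle (electron-transfer) catalysis or thermally, to give the racemic exo adduct, that is 16 together with its enantiomer F3. This racemate is separated from the endo racemate on silica and resolved by preparative HPLC on a chiral stationary phase. The route is rejoined at 16.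

Third, step 14. As the B-ring phenols are unveiled, even weakly basic conditions may open the flavanone through the 2'/4'-phenoxide (quinone-methide pathway) and erode C2, and the free polyphenol may oxidise in air. The fallback sets out from 21 and corrects the epimerisation instead of suppressing it. Because the three cyclohexene stereocentres are fixed, Kuwanon L and its 2R epimer F4 are diastereomers and are separated by reverse-phase preparative HPLC. F4 is re-equilibrated through the ring-opened chalcone (degassed pH 9–10 buffer) to a mixture of 22 and F4 and separated again. The route is rejoined at 22.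

**Further compounds**
F1 | step 13 | flavone analogue of 21 (C2=C3 unsaturated): 2-{2,4-diacetoxy-3-[(1S,5R,6S)-6-(4-acetoxy-2-hydroxybenzoyl)-5-(2,4-diacetoxyphenyl)-3-methylcyclohex-2-en-1-yl]phenyl}-4-oxo-4H-chromene-5,7-diyl diacetate | CC1=C[C@H](c2c(OC(C)=O)ccc(-c3cc(=O)c4c(OC(C)=O)cc(OC(C)=O)cc4o3)c2OC(C)=O)[C@@H](C(=O)c2ccc(OC(C)=O)cc2O)[C@H](c2ccc(OC(C)=O)cc2OC(C)=O)C1
F2 | step 13 | (2R)-epimer of 21 | CC1=C[C@H](c2c(OC(C)=O)ccc([C@H]3CC(=O)c4c(OC(C)=O)cc(OC(C)=O)cc4O3)c2OC(C)=O)[C@@H](C(=O)c2ccc(OC(C)=O)cc2O)[C@H](c2ccc(OC(C)=O)cc2OC(C)=O)C1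
F3 | step 10 | enantiomer of 16, (1R,5S,6R) | CC1=C[C@@H](c2c(OC(C)=O)ccc(Br)c2OC(C)=O)[C@H](C(=O)c2ccc(OC(C)=O)cc2O)[C@@H](c2ccc(OC(C)=O)cc2OC(C)=O)C1
F4 | step 14 | (2R)-epimer of Kuwanon L | CC1=C[C@H](c2c(O)ccc([C@H]3CC(=O)c4c(O)cc(O)cc4O3)c2O)[C@@H](C(=O)c2ccc(O)cc2O)[C@H](c2ccc(O)cc2O)C1
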